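**Retrosynthetic overview**
1. The plan rests on the C1–C3 β-hydroxy ester whose ester oxygen is the C21 oxygen of the 22-membered lactone (the only ring), so the C21 bromoacetate can act as nucleophile towards a C3 aldehyde.
2. Target 63 ⇐ Stille coupling (C24–C25) of (Z)-vinyl iodide 53 with (1Z,3E)-trienylstannane 62 ⇐ desilylation of macrolactone 52.
3. 52 ⇐ SmI2 macro-Reformatsky closure (C2–C3 bond; the ring is formed in this single step) of bromoacetate aldehyde 49.
4. 49 ⇐ C3–C24 chain 44 ⇐ Julia–Kocienski olefination (C14=C15) of sulfone 42 (C3–C14) with aldehyde 24 (C15–C24).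
5. 42 ⇐ Noyori-derived alkyne 31, C8–C10 linchpin 33 and Keck allylation of 37; 24 ⇐ Brown crotylation of 3, Stork–Zhao iodoolefination, cross-metathesis and CBS reduction.

Key step: step 32

Remark: atoms carry the target numbering (C1 lactone carbonyl to C21 ring carbinol, C22–C30 side chain); the ring closure is assumed to favour the 3,5-anti (3S) carbinol, and the first fallback covers the opposite outcome.

Step 1
Reactants: 1 propane-1,3-diol
Product: 2 3-[(4-methoxybenzyl)oxy]propan-1-ol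
Conditions: NaH (1 equiv), 4-methoxybenzyl chloride (1 equiv), n-Bu4NI (cat.), THF, 0 °C to rt; diol in threefold excess
Reagents that add atoms: 4-methoxybenzyl chloride, COc1ccc(CCl)cc1
Why: Williamson etherification, in which the excess of the symmetric diol should hold the reaction at the mono-ether.

Step 2
Reactants: 2 3-[(4-methoxybenzyl)oxy]propan-1-ol
Product: 3 3-[(4-methoxybenzyl)oxy]propanal
Conditions: PhI(OAc)2, TEMPO (cat.), CH2Cl2, rt
Reagents that add atoms: none
Why: TEMPO/PhI(OAc)2 oxidation of a primary alcohol, which should stop cleanly at the aldehyde.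

Step 3
Reactants: 3 3-[(4-methoxybenzyl)oxy]propanal; 4 cis-but-2-ene
Product: 8 (3R,4R)-1-[(4-methoxybenzyl)oxy]-4-methylhex-5-en-3-ol, via (Z)-but-2-enylpotassium 5 (not isolated), via B-(Z)-crotyldiisopinocampheylborane 6 (not isolated), via diisopinocampheylborinate ester 7 (not isolated)
Conditions: 4, KOt-Bu, n-BuLi, THF, −78 to −45 °C; (−)-Ipc2BOMe [from (+)-α-pinene], −78 °C; BF3·OEt2; 3, −78 °C; then NaOH, H2O2
Reagents that add atoms: none
Why: Brown asymmetric crotylboration, in which the (Z)-crotylborane reacts through a closed chair transition state (syn product) and the isopinocampheyl groups derived from (+)-α-pinene should direct it to the Si face of 3, setting 3R,4R (C21 and C20).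

Step 4
Reactants: 8 (3R,4R)-1-[(4-methoxybenzyl)oxy]-4-methylhex-5-en-3-ol
Product: 9 triethyl{[(3R,4R)-1-[(4-methoxybenzyl)oxy]-4-methylhex-5-en-3-yl]oxy}silane
Conditions: TESOTf, 2,6-lutidine, CH2Cl2, −78 °C
Reagents that add atoms: triethylsilyl trifluoromethanesulfonate, CC[Si](CC)(CC)OS(=O)(=O)C(F)(F)F
Why: Silylation of a secondary alcohol with a silyl triflate; the triethylsilyl ether at C21 stays distinguishable from the later tert-butyldimethylsilyl ethers.

Step 5
Reactants: 9 triethyl{[(3R,4R)-1-[(4-methoxybenzyl)oxy]-4-methylhex-5-en-3-yl]oxy}silane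
Product: 10 (3R,4R)-4-methyl-3-[(triethylsilyl)oxy]hex-5-en-1-ol
Conditions: DDQ, CH2Cl2/pH 7 buffer, 0 °C
Reagents that add atoms: none
Why: Oxidative cleavage of a 4-methoxybenzyl ether by DDQ, which under buffered conditions should leave the silyl ether and the alkene untouched.

Step 6
Reactants: 10 (3R,4R)-4-methyl-3-[(triethylsilyl)oxy]hex-5-en-1-ol
Product: 11 (3R,4R)-4-methyl-3-[(triethylsilyl)oxy]hex-5-enal
Conditions: Dess–Martin periodinane, NaHCO3, CH2Cl2, 0 °C to rt
Reagents that add atoms: none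
Why: Dess–Martin oxidation, mild enough for a β-silyloxy aldehyde.

Step 7
Reactants: 11 (3R,4R)-4-methyl-3-[(triethylsilyl)oxy]hex-5-enal; 12 ethyltriphenylphosphonium iodide
Product: 16 triethyl{[(3R,4R,6Z)-7-iodo-3-methylocta-1,6-dien-4-yl]oxy}silane, via ethylidenetriphenylphosphorane 13 (not isolated), via (1-iodoethyl)triphenylphosphonium iodide 14 (not isolated), via (1-iodoethylidene)triphenylphosphorane 15 (not isolated)
Conditions: 12, n-BuLi, THF, rt; I2, −78 °C; NaN(SiMe3)2, −20 °C; then 11, −78 °C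
Reagents that add atoms: iodine, II
Why: Stork–Zhao-type iodoolefination, in which the non-stabilised α-iodo ylide should react under kinetic control to the (Z)-iodoalkene (iodine cis to the chain), as needed for C23=C24.

Step 8
Reactants: 3 3-[(4-methoxybenzyl)oxy]propanal; 17 vinylmagnesium bromide
Product: 18 rac-1-[(4-methoxybenzyl)oxy]pent-4-en-3-ol
Conditions: THF, −78 to 0 °C; aqueous work-up
Reagents that add atoms: none
Why: Grignard 1,2-addition; the racemic carbinol is oxidised in the next step.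

Step 9
Reactants: 18 rac-1-[(4-methoxybenzyl)oxy]pent-4-en-3-ol
Product: 19 5-[(4-methoxybenzyl)oxy]pent-1-en-3-one
Conditions: Dess–Martin periodinane, NaHCO3, CH2Cl2, 0 °C; used at once
Reagents that add atoms: none
Why: Dess–Martin oxidation of an allylic alcohol to the vinyl ketone under non-basic conditions, so that the β-alkoxy group is not eliminated.

Step 10
Reactants: 16 triethyl{[(3R,4R,6Z)-7-iodo-3-methylocta-1,6-dien-4-yl]oxy}silane; 19 5-[(4-methoxybenzyl)oxy]pent-1-en-3-one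
Product: 20 (4E,6R,7R,9Z)-10-iodo-1-[(4-methoxybenzyl)oxy]-6-methyl-7-[(triethylsilyl)oxy]undeca-4,9-dien-3-one
Conditions: RuCl2(H2IMes)(=CH-C6H4-2-O-i-Pr) (second-generation Hoveyda–Grubbs catalyst, 5 mol %), 19 (3 equiv), CH2Cl2, 40 °C
Reagents that add atoms: none
Why: Olefin cross-metathesis of a terminal alkene with an electron-poor vinyl ketone, which should give the (E)-enone (C18=C19) while the trisubstituted iodoalkene stays inert.

Step 11
Reactants: 20 (4E,6R,7R,9Z)-10-iodo-1-[(4-methoxybenzyl)oxy]-6-methyl-7-[(triethylsilyl)oxy]undeca-4,9-dien-3-one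
Product: 21 (3S,4E,6R,7R,9Z)-10-iodo-1-[(4-methoxybenzyl)oxy]-6-methyl-7-[(triethylsilyl)oxy]undeca-4,9-dien-3-ol
Conditions: (R)-2-methyl-CBS-oxazaborolidine (0.3 equiv), catecholborane, toluene, −78 °C
Reagents that add atoms: none
Why: Corey–Bakshi–Shibata 1,2-reduction, in which the enone should bind the catalyst with the alkenyl group as the large substituent so that the (R)-catalyst gives the 3S carbinol (C17).

Step 12
Reactants: 21 (3S,4E,6R,7R,9Z)-10-iodo-1-[(4-methoxybenzyl)oxy]-6-methyl-7-[(triethylsilyl)oxy]undeca-4,9-dien-3-ol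
Product: 22 tert-butyldimethylsilyl ether of 21 (C17 OTBS)
Conditions: TBSOTf, 2,6-lutidine, CH2Cl2, −78 °C
Reagents that add atoms: tert-butyldimethylsilyl trifluoromethanesulfonate, CC(C)(C)[Si](C)(C)OS(=O)(=O)C(F)(F)F
Why: Silylation of the allylic alcohol with a silyl triflate under non-acidic conditions.

Step 13
Reactants: 22 tert-butyldimethylsilyl ether of 21
Product: 23 (3S,4E,6R,7R,9Z)-3-[(tert-butyldimethylsilyl)oxy]-10-iodo-6-methyl-7-[(triethylsilyl)oxy]undeca-4,9-dien-1-ol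
Conditions: DDQ, CH2Cl2/pH 7 buffer, 0 °C
Reagents that add atoms: none
Why: Oxidative 4-methoxybenzyl ether cleavage by DDQ, orthogonal to both silyl ethers and the vinyl iodide.

Step 14
Reactants: 23 (3S,4E,6R,7R,9Z)-3-[(tert-butyldimethylsilyl)oxy]-10-iodo-6-methyl-7-[(triethylsilyl)oxy]undeca-4,9-dien-1-ol
Product: 24 (3S,4E,6R,7R,9Z)-3-[(tert-butyldimethylsilyl)oxy]-10-iodo-6-methyl-7-[(triethylsilyl)oxy]undeca-4,9-dienal (C15–C24 aldehyde)
Conditions: Dess–Martin periodinane, NaHCO3, CH2Cl2, 0 °C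
Reagents that add atoms: none
Why: Dess–Martin oxidation to the β-silyloxy aldehyde without elimination.

Step 15
Reactants: 3 3-[(4-methoxybenzyl)oxy]propanal; 25 ethynyltrimethylsilane
Product: 27 rac-5-[(4-methoxybenzyl)oxy]-1-(trimethylsilyl)pent-1-yn-3-ol, via lithium (trimethylsilyl)acetylide 26 (not isolated)
Conditions: 25, n-BuLi, THF, −78 °C; then 3
Reagents that add atoms: none
Why: 1,2-Addition of a lithium acetylide to an aldehyde; the racemic carbinol is oxidised next.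

Step 16
Reactants: 27 rac-5-[(4-methoxybenzyl)oxy]-1-(trimethylsilyl)pent-1-yn-3-ol
Product: 28 5-[(4-methoxybenzyl)oxy]-1-(trimethylsilyl)pent-1-yn-3-one
Conditions: Dess–Martin periodinane, NaHCO3, CH2Cl2, rt
Reagents that add atoms: none
Why: Dess–Martin oxidation of a propargylic alcohol to the ynone.

Step 17
Reactants: 28 5-[(4-methoxybenzyl)oxy]-1-(trimethylsilyl)pent-1-yn-3-one
Product: 29 (S)-5-[(4-methoxybenzyl)oxy]-1-(trimethylsilyl)pent-1-yn-3-ol
Conditions: RuCl[(S,S)-TsDPEN](p-cymene) (2 mol %), i-PrOH, rt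
Reagents that add atoms: none
Why: Noyori asymmetric transfer hydrogenation of an ynone, in which the alkynyl group takes the place of the aryl group in the organised transition state so that the (S,S)-ligand should give the S propargylic alcohol (C5).

Step 18
Reactants: 29 (S)-5-[(4-methoxybenzyl)oxy]-1-(trimethylsilyl)pent-1-yn-3-ol
Product: 30 (S)-tert-butyl({5-[(4-methoxybenzyl)oxy]-1-(trimethylsilyl)pent-1-yn-3-yl}oxy)dimethylsilane
Conditions: TBSCl, imidazole, DMF, rt
Reagents that add atoms: tert-butyldimethylsilyl chloride, CC(C)(C)[Si](C)(C)Cl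
Why: Standard imidazole-mediated silylation of a secondary propargylic alcohol.

Step 19
Reactants: 30 (S)-tert-butyl({5-[(4-methoxybenzyl)oxy]-1-(trimethylsilyl)pent-1-yn-3-yl}oxy)dimethylsilane
Product: 31 (S)-tert-butyl({5-[(4-methoxybenzyl)oxy]pent-1-yn-3-yl}oxy)dimethylsilane
Conditions: K2CO3, MeOH, rt
Reagents that add atoms: none
Why: Base-mediated protiodesilylation of the alkynylsilane, which leaves the secondary silyl ether intact.

Step 20
Reactants: 32 3-chloro-2-(chloromethyl)prop-1-ene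
Product: 33 tributyl[2-(chloromethyl)prop-2-en-1-yl]stannane
Conditions: Bu3SnH, LiN(i-Pr)2, THF, −78 °C; then 32 (3 equiv), −78 °C
Reagents that add atoms: tributyltin hydride, CCCC[SnH](CCCC)CCCC
Why: SN2 alkylation of tributylstannyllithium by an allylic chloride, with the dichloride in excess so that mono-substitution prevails.

Step 21
Reactants: 31 (S)-tert-butyl({5-[(4-methoxybenzyl)oxy]pent-1-yn-3-yl}oxy)dimethylsilane; 33 tributyl[2-(chloromethyl)prop-2-en-1-yl]stannane
Product: 35 tributyl{(4E,6S)-6-[(tert-butyldimethylsilyl)oxy]-8-[(4-methoxybenzyl)oxy]-2-methylideneoct-4-en-1-yl}stannane, via (E)-alkenylzirconocene chloride 34 (not isolated)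
Conditions: Cp2Zr(H)Cl, THF, rt; then 33 (1.5 equiv), CuCl (10 mol %), 0 °C to rt
Reagents that add atoms: none
Why: Schwartz hydrozirconation (syn, terminal, hence the E alkene C6=C7) followed by copper-catalysed allylation of the alkenylzirconocene, where SN2 and SN2′ attack on the symmetric 2-substituted allyl chloride lead to the same product (C7–C8 bond).

Step 22
Reactants: 36 4-chlorobutan-1-ol
Product: 37 4-chlorobutanal
Conditions: PhI(OAc)2, TEMPO (cat.), CH2Cl2, rt; used as a fresh solution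
Reagents that add atoms: none
Why: TEMPO/PhI(OAc)2 oxidation of a primary alcohol to the aldehyde under neutral conditions.

Step 23
Reactants: 35 tributyl{(4E,6S)-6-[(tert-butyldimethylsilyl)oxy]-8-[(4-methoxybenzyl)oxy]-2-methylideneoct-4-en-1-yl}stannane; 37 4-chlorobutanal
Product: 39 (4R,8E,10S)-10-[(tert-butyldimethylsilyl)oxy]-1-chloro-12-[(4-methoxybenzyl)oxy]-6-methylidenedodec-8-en-4-ol, via tributylstannyl ether 38 (not isolated)
Conditions: (S)-BINOL (20 mol %), Ti(O-i-Pr)4 (10 mol %), 4 Å MS, 37 (2 equiv), CH2Cl2, −20 °C; aq NaHCO3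
Reagents that add atoms: none
Why: Keck catalytic asymmetric allylation, in which the BINOL–titanium Lewis acid activates the aldehyde for open SE2′ addition of the 2-substituted allylstannane (C10–C11 bond) and (S)-BINOL should direct attack to the Si face, setting 4R (C11).

Step 24
Reactants: 39 (4R,8E,10S)-10-[(tert-butyldimethylsilyl)oxy]-1-chloro-12-[(4-methoxybenzyl)oxy]-6-methylidenedodec-8-en-4-ol
Product: 40 (4R,8E,10S)-4,10-bis[(tert-butyldimethylsilyl)oxy]-1-chloro-12-[(4-methoxybenzyl)oxy]-6-methylidenedodec-8-ene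
Conditions: TBSOTf, 2,6-lutidine, CH2Cl2, −78 °C
Reagents that add atoms: tert-butyldimethylsilyl trifluoromethanesulfonate, CC(C)(C)[Si](C)(C)OS(=O)(=O)C(F)(F)F
Why: Silylation with a silyl triflate and a hindered base, which avoids the alkoxide that could cyclise onto an electrophilic site.

Step 25
Reactants: 40 (4R,8E,10S)-4,10-bis[(tert-butyldimethylsilyl)oxy]-1-chloro-12-[(4-methoxybenzyl)oxy]-6-methylidenedodec-8-ene
Product: 41 5-{[(4R,8E,10S)-4,10-bis[(tert-butyldimethylsilyl)oxy]-12-[(4-methoxybenzyl)oxy]-6-methylidenedodec-8-en-1-yl]sulfanyl}-1-phenyl-1H-tetrazole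
Conditions: 1-phenyl-1H-tetrazole-5-thiol, K2CO3, NaI (cat.), DMF, 50 °C
Reagents that add atoms: 1-phenyl-1H-tetrazole-5-thiol, Sc1nnnn1-c1ccccc1
Why: SN2 thioetherification of the primary chloride by the tetrazolyl thiolate, assisted by in situ halide exchange.

Step 26
Reactants: 41 tetrazolyl sulfide
Product: 42 5-{[(4R,8E,10S)-4,10-bis[(tert-butyldimethylsilyl)oxy]-12-[(4-methoxybenzyl)oxy]-6-methylidenedodec-8-en-1-yl]sulfonyl}-1-phenyl-1H-tetrazole (C3–C14 sulfone)
Conditions: (NH4)6Mo7O24·4H2O (20 mol %), 30% H2O2, EtOH, 0 °C to rt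
Reagents that add atoms: hydrogen peroxide, OO
Why: Molybdate-catalysed peroxide oxidation of the sulfide to the sulfone, which should spare the unactivated alkenes and the ethers.

Step 27
Reactants: 42 C3–C14 sulfone; 24 C15–C24 aldehyde
Product: 44 C3–C24 chain with C3 OPMB, C5/C11/C17 OTBS, C21 OTES and C24 (Z)-iodide (6E,14E,18E; 5S,11R,17S,20R,21R), via potassium sulfonyl carbanion 43 (not isolated)
Conditions: KN(SiMe3)2, DME, −60 °C; then 24, −60 °C to rt
Reagents that add atoms: none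
Why: Julia–Kocienski olefination, in which addition of the metalated tetrazolyl sulfone, Smiles rearrangement and loss of SO2 should give the (E)-alkene C14=C15 under potassium/DME conditions.

Step 28
Reactants: 44 C3–C24 chain (C21 OTES)
Product: 45 C21 alcohol (C3 OPMB, three OTBS, C24 iodide)
Conditions: PPTS, MeOH/CH2Cl2, 0 °C to rt
Reagents that add atoms: none
Why: Acid-catalysed methanolysis that should remove the triethylsilyl ether selectively, because the tert-butyldimethylsilyl ethers are cleaved much more slowly.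

Step 29
Reactants: 45 C21 alcohol; 46 bromoacetyl bromide
Product: 47 C21 bromoacetate (C3 OPMB)
Conditions: pyridine, CH2Cl2, −20 to 0 °C
Reagents that add atoms: none
Why: Acylation of the secondary alcohol with an acyl bromide under mild base, short enough to avoid quaternisation of the bromoacetate.

Step 30
Reactants: 47 C21 bromoacetate (C3 OPMB)
Product: 48 C21 bromoacetate C3 alcohol
Conditions: DDQ, CH2Cl2/pH 7 buffer, 0 °C
Reagents that add atoms: none
Why: Oxidative 4-methoxybenzyl ether cleavage by DDQ, which tolerates the bromoacetate, silyl ethers and vinyl iodide.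

Step 31
Reactants: 48 C21 bromoacetate C3 alcohol
Product: 49 C21 bromoacetate C3 aldehyde (three OTBS, C24 (Z)-iodide)
Conditions: Dess–Martin periodinane, NaHCO3, CH2Cl2, 0 °C
Reagents that add atoms: none
Why: Dess–Martin oxidation to the β-silyloxy aldehyde under buffered, non-nucleophilic conditions.

Step 32
Reactants: 49 C21 bromoacetate C3 aldehyde
Product: 52 22-membered β-hydroxy macrolactone (free 3S hydroxyl, three OTBS, C24 (Z)-iodide), via samarium enolate 50 (not isolated), via samarium aldolate 51 (not isolated)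
Conditions: SmI2 (0.1 M in THF, 4 equiv), THF, −78 °C, 49 added slowly (final 1 mM); then aq NH4Cl
Reagents that add atoms: none
Why: Two single-electron transfers from divalent samarium cleave the C2–Br bond and give the trivalent samarium enolate 50 of the C21 acetate, which adds to the C3 aldehyde through a chair-like transition state in which samarium bridges the enolate and aldehyde oxygens. The closest known reaction type is the SmI2-mediated intramolecular Reformatsky reaction used to close medium and large lactones. The 22-membered ring is closed in an exo-trig mode by the C2–C3 bond, at high dilution so that closure outruns intermolecular addition. The new C3 stereocentre is expected to form 1,3-anti to the C5 silyl ether (polar, non-chelating β-silyloxy model inside the macrocyclic transition state), that is 3S. The step needs chemoselective reduction of the α-bromo ester beside the aldehyde and the C24 vinyl iodide, which the much faster electron transfer to α-halo esters at −78 °C without HMPA should secure.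

Step 33
Reactants: 52 22-membered β-hydroxy macrolactone
Product: 53 tetraol macrolactone with C24 (Z)-iodide
Conditions: HF·pyridine, pyridine, THF, 0 °C to rt
Reagents that add atoms: none
Why: Buffered fluoride desilylation, chosen to avoid base-induced retro-aldol cleavage or translactonisation of the 3,5-dihydroxy lactone.

Step 34
Reactants: 54 (E)-pent-2-en-4-yn-1-ol
Product: 56 (E)-5-(tributylstannyl)pent-2-en-4-yn-1-ol, via dilithio derivative 55 (not isolated)
Conditions: n-BuLi (2.1 equiv), THF, −78 °C; Bu3SnCl (1.0 equiv)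
Reagents that add atoms: tributyltin chloride, CCCC[Sn](Cl)(CCCC)CCCC
Why: Stannylation of the acetylide carbon of the alkoxide–acetylide dianion, the carbon nucleophile reacting in preference to the alkoxide.

Step 35
Reactants: 56 (E)-5-(tributylstannyl)pent-2-en-4-yn-1-ol
Product: 58 (2E,4Z)-5-(tributylstannyl)penta-2,4-dien-1-ol, via stannyl zirconocene 57 (not isolated)
Conditions: Cp2Zr(H)Cl (2.5 equiv), THF, rt; then H2O
Reagents that add atoms: none
Why: Hydrozirconation of a stannylalkyne (syn addition) and protonolysis of the C–Zr bond with retention, which should give the (Z)-vinylstannane (C25=C26).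

Step 36
Reactants: 58 (2E,4Z)-5-(tributylstannyl)penta-2,4-dien-1-ol
Product: 59 (2E,4Z)-5-(tributylstannyl)penta-2,4-dienal
Conditions: MnO2, CH2Cl2, 0 °C, dark; used at once
Reagents that add atoms: none
Why: Neutral MnO2 oxidation of an allylic alcohol, which avoids the acid that would protodestannylate or isomerise the (Z)-stannane.

Step 37
Reactants: 59 (2E,4Z)-5-(tributylstannyl)penta-2,4-dienal; 60 methyltriphenylphosphonium bromide
Product: 62 tributyl[(1Z,3E)-hexa-1,3,5-trien-1-yl]stannane, via methylidenetriphenylphosphorane 61 (not isolated)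
Conditions: 60, KN(SiMe3)2, THF, 0 °C; then 59, −78 to 0 °C, dark
Reagents that add atoms: none
Why: Wittig methylenation, which adds the terminal C29=C30 alkene without touching the existing alkene geometries.

Step 38
Reactants: 53 tetraol macrolactone with C24 (Z)-iodide; 62 tributyl[(1Z,3E)-hexa-1,3,5-trien-1-yl]stannane
Product: 63 target (CNP0313104.1)
Conditions: Pd2(dba)3 (10 mol %), AsPh3 (40 mol %), DMF, rt, dark
Reagents that add atoms: none
Why: Stille coupling (C24–C25), which proceeds with retention at both alkenyl partners and tolerates free hydroxyl groups and the lactone.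

**Compound list**
1 | propane-1,3-diol | OCCCO | starting material
2 | 3-[(4-methoxybenzyl)oxy]propan-1-ol | COc1ccc(COCCCO)cc1 | intermediate
3 | 3-[(4-methoxybenzyl)oxy]propanal | COc1ccc(COCCC=O)cc1 | intermediate
4 | cis-but-2-ene | C/C=C\C | starting material
5 | (Z)-but-2-enylpotassium | C/C=C\C[K] | intermediate
6 | B-(Z)-crotyldiisopinocampheylborane, isopinocampheyl groups from (+)-α-pinene | C/C=C\CB([C@@H]1C[C@@H]2C[C@H]([C@H]1C)C2(C)C)[C@@H]1C[C@@H]2C[C@H]([C@H]1C)C2(C)C | intermediate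
7 | diisopinocampheylborinate ester of 8 | C=C[C@@H](C)[C@H](OB([C@@H]1C[C@@H]2C[C@H]([C@H]1C)C2(C)C)[C@@H]1C[C@@H]2C[C@H]([C@H]1C)C2(C)C)CCOCc1ccc(OC)cc1 | intermediate
8 | (3R,4R)-1-[(4-methoxybenzyl)oxy]-4-methylhex-5-en-3-ol | C=C[C@@H](C)[C@H](O)CCOCc1ccc(OC)cc1 | intermediate
9 | triethyl{[(3R,4R)-1-[(4-methoxybenzyl)oxy]-4-methylhex-5-en-3-yl]oxy}silane | C=C[C@@H](C)[C@H](O[Si](CC)(CC)CC)CCOCc1ccc(OC)cc1 | intermediate
10 | (3R,4R)-4-methyl-3-[(triethylsilyl)oxy]hex-5-en-1-ol | C=C[C@@H](C)[C@H](O[Si](CC)(CC)CC)CCO | intermediate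
11 | (3R,4R)-4-methyl-3-[(triethylsilyl)oxy]hex-5-enal | C=C[C@@H](C)[C@H](O[Si](CC)(CC)CC)CC=O | intermediate
12 | ethyltriphenylphosphonium iodide | CC[P+](c1ccccc1)(c1ccccc1)c1ccccc1.[I-] | starting material
13 | ethylidenetriphenylphosphorane | CC=P(c1ccccc1)(c1ccccc1)c1ccccc1 | intermediate
14 | (1-iodoethyl)triphenylphosphonium iodide | CC(I)[P+](c1ccccc1)(c1ccccc1)c1ccccc1.[I-] | intermediate
15 | (1-iodoethylidene)triphenylphosphorane | CC(I)=P(c1ccccc1)(c1ccccc1)c1ccccc1 | intermediate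
16 | triethyl{[(3R,4R,6Z)-7-iodo-3-methylocta-1,6-dien-4-yl]oxy}silane | C=C[C@@H](C)[C@H](O[Si](CC)(CC)CC)C/C=C(/C)I | intermediate
17 | vinylmagnesium bromide | C=C[Mg]Br | starting material
18 | rac-1-[(4-methoxybenzyl)oxy]pent-4-en-3-ol | COc1ccc(COCCC(O)C=C)cc1 | intermediate
19 | 5-[(4-methoxybenzyl)oxy]pent-1-en-3-one | COc1ccc(COCCC(=O)C=C)cc1 | intermediate
20 | (4E,6R,7R,9Z)-10-iodo-1-[(4-methoxybenzyl)oxy]-6-methyl-7-[(triethylsilyl)oxy]undeca-4,9-dien-3-one | COc1ccc(COCCC(=O)/C=C/[C@@H](C)[C@H](O[Si](CC)(CC)CC)C/C=C(/C)I)cc1 | intermediate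
21 | (3S,4E,6R,7R,9Z)-10-iodo-1-[(4-methoxybenzyl)oxy]-6-methyl-7-[(triethylsilyl)oxy]undeca-4,9-dien-3-ol | COc1ccc(COCC[C@H](O)/C=C/[C@@H](C)[C@H](O[Si](CC)(CC)CC)C/C=C(/C)I)cc1 | intermediate
22 | tert-butyldimethylsilyl ether of 21 (C17 OTBS) | COc1ccc(COCC[C@H](O[Si](C)(C)C(C)(C)C)/C=C/[C@@H](C)[C@H](O[Si](CC)(CC)CC)C/C=C(/C)I)cc1 | intermediate
23 | (3S,4E,6R,7R,9Z)-3-[(tert-butyldimethylsilyl)oxy]-10-iodo-6-methyl-7-[(triethylsilyl)oxy]undeca-4,9-dien-1-ol | OCC[C@H](O[Si](C)(C)C(C)(C)C)/C=C/[C@@H](C)[C@H](O[Si](CC)(CC)CC)C/C=C(/C)I | intermediate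
24 | (3S,4E,6R,7R,9Z)-3-[(tert-butyldimethylsilyl)oxy]-10-iodo-6-methyl-7-[(triethylsilyl)oxy]undeca-4,9-dienal (C15–C24 aldehyde) | O=CC[C@H](O[Si](C)(C)C(C)(C)C)/C=C/[C@@H](C)[C@H](O[Si](CC)(CC)CC)C/C=C(/C)I | intermediate
25 | ethynyltrimethylsilane | C#C[Si](C)(C)C | starting material
26 | lithium (trimethylsilyl)acetylide | [Li]C#C[Si](C)(C)C | intermediate
27 | rac-5-[(4-methoxybenzyl)oxy]-1-(trimethylsilyl)pent-1-yn-3-ol | COc1ccc(COCCC(O)C#C[Si](C)(C)C)cc1 | intermediate
28 | 5-[(4-methoxybenzyl)oxy]-1-(trimethylsilyl)pent-1-yn-3-one | COc1ccc(COCCC(=O)C#C[Si](C)(C)C)cc1 | intermediate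
29 | (S)-5-[(4-methoxybenzyl)oxy]-1-(trimethylsilyl)pent-1-yn-3-ol | COc1ccc(COCC[C@H](O)C#C[Si](C)(C)C)cc1 | intermediate
30 | (S)-tert-butyl({5-[(4-methoxybenzyl)oxy]-1-(trimethylsilyl)pent-1-yn-3-yl}oxy)dimethylsilane | COc1ccc(COCC[C@H](O[Si](C)(C)C(C)(C)C)C#C[Si](C)(C)C)cc1 | intermediate
31 | (S)-tert-butyl({5-[(4-methoxybenzyl)oxy]pent-1-yn-3-yl}oxy)dimethylsilane | COc1ccc(COCC[C@H](O[Si](C)(C)C(C)(C)C)C#C)cc1 | intermediate
32 | 3-chloro-2-(chloromethyl)prop-1-ene | C=C(CCl)CCl | starting material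
33 | tributyl[2-(chloromethyl)prop-2-en-1-yl]stannane | C=C(CCl)C[Sn](CCCC)(CCCC)CCCC | intermediate
34 | (E)-alkenylzirconocene chloride from 31 | COc1ccc(COCC[C@H](O[Si](C)(C)C(C)(C)C)/C=C/[Zr](Cl)(C2C=CC=C2)C2C=CC=C2)cc1 | intermediate
35 | tributyl{(4E,6S)-6-[(tert-butyldimethylsilyl)oxy]-8-[(4-methoxybenzyl)oxy]-2-methylideneoct-4-en-1-yl}stannane | COc1ccc(COCC[C@H](O[Si](C)(C)C(C)(C)C)/C=C/CC(=C)C[Sn](CCCC)(CCCC)CCCC)cc1 | intermediate
36 | 4-chlorobutan-1-ol | OCCCCCl | starting material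
37 | 4-chlorobutanal | O=CCCCCl | intermediate
38 | tributylstannyl ether of 39 | COc1ccc(COCC[C@H](O[Si](C)(C)C(C)(C)C)/C=C/CC(=C)C[C@H](O[Sn](CCCC)(CCCC)CCCC)CCCCl)cc1 | intermediate
39 | (4R,8E,10S)-10-[(tert-butyldimethylsilyl)oxy]-1-chloro-12-[(4-methoxybenzyl)oxy]-6-methylidenedodec-8-en-4-ol | COc1ccc(COCC[C@H](O[Si](C)(C)C(C)(C)C)/C=C/CC(=C)C[C@H](O)CCCCl)cc1 | intermediate
40 | (4R,8E,10S)-4,10-bis[(tert-butyldimethylsilyl)oxy]-1-chloro-12-[(4-methoxybenzyl)oxy]-6-methylidenedodec-8-ene | COc1ccc(COCC[C@H](O[Si](C)(C)C(C)(C)C)/C=C/CC(=C)C[C@H](O[Si](C)(C)C(C)(C)C)CCCCl)cc1 | intermediate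
41 | 1-phenyl-1H-tetrazol-5-yl sulfide of the C3–C14 unit | COc1ccc(COCC[C@H](O[Si](C)(C)C(C)(C)C)/C=C/CC(=C)C[C@H](O[Si](C)(C)C(C)(C)C)CCCSc2nnnn2-c2ccccc2)cc1 | intermediate
42 | 1-phenyl-1H-tetrazol-5-yl sulfone of the C3–C14 unit | COc1ccc(COCC[C@H](O[Si](C)(C)C(C)(C)C)/C=C/CC(=C)C[C@H](O[Si](C)(C)C(C)(C)C)CCCS(=O)(=O)c2nnnn2-c2ccccc2)cc1 | intermediate
43 | potassium α-sulfonyl carbanion of 42 | COc1ccc(COCC[C@H](O[Si](C)(C)C(C)(C)C)/C=C/CC(=C)C[C@H](O[Si](C)(C)C(C)(C)C)CC[CH-]S(=O)(=O)c2nnnn2-c2ccccc2)cc1.[K+] | intermediate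
44 | C3–C24 chain: C3 OPMB; C5, C11, C17 OTBS; C21 OTES; C24 (Z)-iodide; 6E,14E,18E; 5S,11R,17S,20R,21R | I\C(C)=C/C[C@@H](O[Si](CC)(CC)CC)[C@H](C)/C=C/[C@@H](O[Si](C)(C)C(C)(C)C)C/C=C/CC[C@@H](O[Si](C)(C)C(C)(C)C)CC(=C)C/C=C/[C@@H](O[Si](C)(C)C(C)(C)C)CCOCc1ccc(OC)cc1 | intermediate
45 | C21 alcohol of the chain (C3 OPMB, three OTBS) | I\C(C)=C/C[C@@H](O)[C@H](C)/C=C/[C@@H](O[Si](C)(C)C(C)(C)C)C/C=C/CC[C@@H](O[Si](C)(C)C(C)(C)C)CC(=C)C/C=C/[C@@H](O[Si](C)(C)C(C)(C)C)CCOCc1ccc(OC)cc1 | intermediate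
46 | bromoacetyl bromide | BrCC(=O)Br | starting material
47 | C21 bromoacetate, C3 OPMB | I\C(C)=C/C[C@@H](OC(=O)CBr)[C@H](C)/C=C/[C@@H](O[Si](C)(C)C(C)(C)C)C/C=C/CC[C@@H](O[Si](C)(C)C(C)(C)C)CC(=C)C/C=C/[C@@H](O[Si](C)(C)C(C)(C)C)CCOCc1ccc(OC)cc1 | intermediate
48 | C21 bromoacetate, C3 alcohol | I\C(C)=C/C[C@@H](OC(=O)CBr)[C@H](C)/C=C/[C@@H](O[Si](C)(C)C(C)(C)C)C/C=C/CC[C@@H](O[Si](C)(C)C(C)(C)C)CC(=C)C/C=C/[C@@H](O[Si](C)(C)C(C)(C)C)CCO | intermediate
49 | C21 bromoacetate, C3 aldehyde (three OTBS, C24 (Z)-iodide) | I\C(C)=C/C[C@@H](OC(=O)CBr)[C@H](C)/C=C/[C@@H](O[Si](C)(C)C(C)(C)C)C/C=C/CC[C@@H](O[Si](C)(C)C(C)(C)C)CC(=C)C/C=C/[C@@H](O[Si](C)(C)C(C)(C)C)CC=O | intermediate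
50 | trivalent samarium enolate of the C21 acetate | I\C(C)=C/C[C@@H](OC(=C)O[Sm](I)I)[C@H](C)/C=C/[C@@H](O[Si](C)(C)C(C)(C)C)C/C=C/CC[C@@H](O[Si](C)(C)C(C)(C)C)CC(=C)C/C=C/[C@@H](O[Si](C)(C)C(C)(C)C)CC=O | intermediate
51 | samarium aldolate of 52 | I\C(C)=C/C[C@H]1OC(=O)C[C@@H](O[Sm](I)I)C[C@H](O[Si](C)(C)C(C)(C)C)/C=C/CC(=C)C[C@H](O[Si](C)(C)C(C)(C)C)CC/C=C/C[C@H](O[Si](C)(C)C(C)(C)C)/C=C/[C@H]1C | intermediate
52 | 22-membered β-hydroxy macrolactone (3S hydroxyl free; C5, C11, C17 OTBS; C24 (Z)-iodide) | I\C(C)=C/C[C@H]1OC(=O)C[C@@H](O)C[C@H](O[Si](C)(C)C(C)(C)C)/C=C/CC(=C)C[C@H](O[Si](C)(C)C(C)(C)C)CC/C=C/C[C@H](O[Si](C)(C)C(C)(C)C)/C=C/[C@H]1C | intermediate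
53 | tetraol macrolactone with C24 (Z)-iodide | I\C(C)=C/C[C@H]1OC(=O)C[C@@H](O)C[C@H](O)/C=C/CC(=C)C[C@H](O)CC/C=C/C[C@H](O)/C=C/[C@H]1C | intermediate
54 | (E)-pent-2-en-4-yn-1-ol | C#C/C=C/CO | starting material
55 | dilithio derivative of 54 (alkoxide and acetylide) | [Li]C#C/C=C/CO[Li] | intermediate
56 | (E)-5-(tributylstannyl)pent-2-en-4-yn-1-ol | CCCC[Sn](CCCC)(CCCC)C#C/C=C/CO | intermediate
57 | 1-stannyl-1-zirconocenyl diene (zirconium alkoxide) from 56 | CCCC[Sn](CCCC)(CCCC)/C(=C\C=C\CO[Zr](Cl)(C1C=CC=C1)C1C=CC=C1)[Zr](Cl)(C1C=CC=C1)C1C=CC=C1 | intermediate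
58 | (2E,4Z)-5-(tributylstannyl)penta-2,4-dien-1-ol | CCCC[Sn](CCCC)(CCCC)/C=C\C=C\CO | intermediate
59 | (2E,4Z)-5-(tributylstannyl)penta-2,4-dienal | CCCC[Sn](CCCC)(CCCC)/C=C\C=C\C=O | intermediate
60 | methyltriphenylphosphonium bromide | C[P+](c1ccccc1)(c1ccccc1)c1ccccc1.[Br-] | starting material
61 | methylidenetriphenylphosphorane | C=P(c1ccccc1)(c1ccccc1)c1ccccc1 | intermediate
62 | tributyl[(1Z,3E)-hexa-1,3,5-trien-1-yl]stannane | CCCC[Sn](CCCC)(CCCC)/C=C\C=C\C=C | intermediate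
63 | CNP0313104.1 (3S,5S,11R,17S,20R,21R; 6E,14E,18E,23Z,25Z,27E) | C=C/C=C/C=C\C(C)=C/C[C@H]1OC(=O)C[C@@H](O)C[C@H](O)/C=C/CC(=C)C[C@H](O)CC/C=C/C[C@H](O)/C=C/[C@H]1C | target

**Step count and risks**
Total step count: 38. Longest linear sequence: 20 steps (1, 2, 15–19, 21, 23–33, 38).

Steps most likely to fail:

1. Step 32. The ring-closing aldol may show poor facial selectivity at C3, or intermolecular addition may compete with closure. Fallback for the stereochemical problem: the C3-epimer mixture of 52 is oxidised with Dess–Martin periodinane to the 3-oxo macrolactone F1, and HF·pyridine then frees the hydroxyl groups to give the 3-oxo triol F2. Reduction with Me4NBH(OAc)3 in MeCN/AcOH at −30 °C, directed by the free C5 hydroxyl, should deliver the 3,5-anti diol. The fallback sets out from 52 and comes back at 53.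

2. Step 38. The (Z)-trienylstannane may lose its geometry or undergo protodestannylation during its preparation (steps 36 and 37) or during the coupling. Fallback without a stannane: 54 is oxidised with MnO2 to (E)-pent-2-en-4-ynal F3, and Wittig methylenation gives (E)-hexa-1,3-dien-5-yne F4, handled as a solution. Sonogashira coupling of F4 with 53 (Pd(PPh3)4, CuI, Et3N, DMF) gives the 25,26-didehydro compound F5. Semi-reduction of the conjugated triple bond with zinc activated by Cu(OAc)2 and AgNO3 in MeOH/H2O should form the (Z)-C25=C26 alkene. The fallback sets out from 54 and 53 and comes back at 63.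

3. Step 23. The bulky, functionalised allylstannane may turn over slowly and the enantioselectivity may erode. Fallback that sets C11 on a small substrate and forms the C7–C8 bond afterwards: tributyl{2-[(trimethylsilyl)methyl]prop-2-en-1-yl}stannane F6 is made from commercial [2-(chloromethyl)allyl]trimethylsilane and Bu3SnLi. Addition of F6 to 37 under the same (S)-BINOL/Ti(O-i-Pr)4 catalysis gives (4R)-1-chloro-6-[(trimethylsilyl)methyl]hept-6-en-4-ol F7, which TBSOTf/2,6-lutidine converts to the silyl ether F8. Bromodesilylation of the allylsilane with NBS at −78 °C gives the allylic bromide F9. CuCl-catalysed coupling of F9 with alkenylzirconocene 34 (from 31 and Cp2Zr(H)Cl) joins C7 to C8. The fallback sets out from 37 and 31 and comes back at 40.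

Further compounds
F1 | step 32 | 3-oxo macrolactone (C5, C11, C17 OTBS; C24 (Z)-iodide) | I\C(C)=C/C[C@H]1OC(=O)CC(=O)C[C@H](O[Si](C)(C)C(C)(C)C)/C=C/CC(=C)C[C@H](O[Si](C)(C)C(C)(C)C)CC/C=C/C[C@H](O[Si](C)(C)C(C)(C)C)/C=C/[C@H]1C
F2 | step 32 | 3-oxo macrolactone triol (C24 (Z)-iodide) | I\C(C)=C/C[C@H]1OC(=O)CC(=O)C[C@H](O)/C=C/CC(=C)C[C@H](O)CC/C=C/C[C@H](O)/C=C/[C@H]1C
F3 | step 38 | (E)-pent-2-en-4-ynal | C#C/C=C/C=O
F4 | step 38 | (E)-hexa-1,3-dien-5-yne | C#C/C=C/C=C
F5 | step 38 | 25,26-didehydro analogue of the target (C25≡C26 dienyne) | C=C/C=C/C#C\C(C)=C/C[C@H]1OC(=O)C[C@@H](O)C[C@H](O)/C=C/CC(=C)C[C@H](O)CC/C=C/C[C@H](O)/C=C/[C@H]1C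
F6 | step 23 | tributyl{2-[(trimethylsilyl)methyl]prop-2-en-1-yl}stannane | C=C(C[Si](C)(C)C)C[Sn](CCCC)(CCCC)CCCC
F7 | step 23 | (4R)-1-chloro-6-[(trimethylsilyl)methyl]hept-6-en-4-ol | ClCCC[C@@H](O)CC(=C)C[Si](C)(C)C
F8 | step 23 | tert-butyldimethylsilyl ether of F7 | ClCCC[C@@H](O[Si](C)(C)C(C)(C)C)CC(=C)C[Si](C)(C)C
F9 | step 23 | tert-butyl{[(4R)-6-(bromomethyl)-1-chlorohept-6-en-4-yl]oxy}dimethylsilane | ClCCC[C@@H](O[Si](C)(C)C(C)(C)C)CC(=C)CBr
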